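I decided to keep time by the catalyst and not by the clock, since both catalysed steps run in proportion to a catalyst that has to appear first.

    reagent + catalyst + intermediate → catalyst + target (k1 = 0.010 L² mol⁻² min⁻¹)
    starting material + catalyst ⇌ catalyst + intermediate (K2 = 9.5, k2 = 0.010 L mol⁻¹ min⁻¹)
    precatalyst → catalyst (k3 = 3.1 × 10⁻⁴ min⁻¹)
    target → over-reaction product (k4 = 1.4 × 10⁻⁴ min⁻¹)

- west: starting material 2.0 M; reagent 0.900 equiv; precatalyst 0.77 mol%; time 6.0 d
- north-east: starting material 2.0 M; reagent 0.900 equiv; precatalyst 0.77 mol%; time 5.0 d

1. which of the two there is more of at the end, west (over-reaction product / target)
2. which of the two there is more of at the end, north-east (over-reaction product / target)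
3. how much target is there at the end, in percent of the starting material charged: west
4. how much target is there at the end, in percent of the starting material charged: north-east

At full release c(catalyst) is 0.0154 M, which makes the feed from starting material to intermediate pseudo-first-order with 1.54 × 10⁻⁴ min⁻¹. With reagent held at its charge, the coupling to target has 2.77 × 10⁻⁴ min⁻¹; I dropped the backward run. Catalyst is released first-order, so I weighted the run time by the share released and called the result working time. As precatalyst is released, the gap to the clock approaches the activation lag, the mean life of the precatalyst, 2.24 d.

This gave 3.91 d of working time in the west and 3.00 d in the north-east. The starting material left came to 42.0% and 51.4%, and the chain of two steps passed 31.7% and 22.1% through to target. Dating that target at mid-run, I kept 17.3% in the west and 13.3% in the north-east, which is more than went on to over-reaction product.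

Of the settings, time adds working time. The loading scales both catalysed steps. Reagent speeds the coupling and leaves the feed as it is. More starting material at fixed equivalents and loading raises c(catalyst) and c(reagent) together, so I expected it to count first.

The forecast named target in both flasks, with 17.7% in the west and 14.3% in the north-east, slightly above mine, holding that “the run is still far from complete”.

The flask gave 19.2% of target against 8.27% of over-reaction product in the west, and 14.9% against 4.81% in the north-east. Moved alone, the settings ranked for the north-east: starting material (8.1 points), then time (5.9 points), then precatalyst (5.4 points), then reagent (2.8 points). Put to use on the extra day of the west, the lag gives 0.910 d of working time, nearly all of that day.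

Read at 30 h, the same north-east flask has by my reckoning 7.01 h of working time, which gives 93.7% of the starting material left. The computed flask holds 93.7%, with 0.335% of target.

All constants were drawn at random within sensible limits; the run is a simulation.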